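## Structural features

The target 19 is a 5,6,7,8-tetrahydro-1H-isochromen-8-one: a 2H-pyran ring (O2, C1H2, C8a, C4a, C4, C3) fused through the tetrasubstituted C4a=C8a alkene to a cyclohexenone ring (C8 ketone, C7, C6, C5H2), with an (E)-prop-1-enyl chain on C3. The two stereocentres are neighbours: C7 (S) is quaternary and carries methyl and an acyloxy group between the C8 ketone and C6, and C6 (R) is a secondary carbinol; the two oxygens are trans. The C7 oxygen is esterified with 4-hydroxy-2-methoxy-6-methylbenzoic acid, a 2,6-disubstituted benzoate on a tertiary alcohol, which is the kind of ester least accessible by acylation. Fragile elements are the push–pull enol ether O2–C3=C4–C4a=C8a–C8=O (acid-labile, no hydrogenation possible), the β-hydroxy ketone C6–C7–C8 (retro-aldol and acyl shift under base), the C5 hydrogens (γ to the enone and β to the C6 oxygen, so elimination through the dienolate threatens), the free phenol and the (E)-alkene. The real difficulty is the contiguous array C8(=O)–C7(Me)(O-aroyl)–C6(OH)–C5H2, with its hindered ester and trans relation, placed next to a tetrasubstituted alkene that carries two different carbon arms. The key step exploits the fact that C8, C7, C6 and C5 form a four-carbon chain holding all the oxygenation and both stereocentres of the carbocycle, which is a cyclobutanone, while C8a and C4a are the two carbons of an alkyne that bears the CH2O group and the enyne arm. Inserting that alkyne into the C8–C5 bond gives the cyclohexenone.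

## Logic of the disconnections

19 to 18: the O2–C3 enol-ether bond of the pyran is cut. The dienyl ether is the most acid-sensitive unit and is best made last; opening it turns C3 and C4 into alkyne carbons and the bicycle into a monocycle whose enyne arm can pass through metal chemistry. The forward step must add the C1 hydroxyl to C3 (6-endo) and not to C4 (5-exo), with a catalyst that tolerates a free phenol and a β-hydroxy ketone.

18 to 17: the three O–H bonds are traced back to O–Si bonds. One kind of protecting group on the primary, the secondary and the phenolic oxygen allows a single deprotection; the forward step must be a fluoride source that is not basic.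

17 to 11 and 16: the bonds C8–C8a and C4a–C5 are cut. This removes the tetrasubstituted alkene with both its arms as one alkyne and leaves a four-membered ketone that already holds C7, C6 and the ester. The route becomes convergent and the key step creates no stereocentre. The forward step must cleave C8–C5 and not C8–C7, must engage the alkyne nearer the silyl ether with C8 going to C8a, and must close the ring before the C6 silyloxy group is lost.

11 to 10: no bond is cut; the enantiomers are separated. The ketene that precedes 10 is planar and achiral, so a racemate is unavoidable without an auxiliary; the demand is a separable, configurationally stable ketone, which a quaternary C7 and a non-enolisable C6 provide.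

10 to 9 and 7: the bonds C6–C7 and C5–C8 are cut. This is the only disconnection that builds the quaternary C7 with the hindered ester already on it, from a two-carbon ketene and a two-carbon enol ether. The forward cycloaddition must put the silyloxy group on C6 (electronic control) and trans to the acyloxy group (approach control).

9 to 8, 6, 5, 4 and 3: functional-group changes only. These are C=C=O from H–C–COCl, acid chloride from acid, acid from benzyl ester, aryl O–CH3 from the hydrogen-bonded phenol, and aryl O–Si from the free phenol. The order is dictated by reactivity: the unchelated C4 hydroxyl must be blocked before the C2 hydroxyl can be methylated, and the benzyl group must go while no alkene is present.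

3 to 1 and 2: the alkyl–oxygen bond of the benzoate is cut, not the acyl–oxygen bond. A carboxylate attacking a secondary bromide is indifferent to the two ortho substituents that would block acylation; the forward step must ionise the acid and not the phenols.

16 to 15 and 14: the C(sp)–C(sp) bond between the two alkynes is cut, giving a bromoalkyne and a terminal alkyne of very different polarity, so cross-coupling can outrun homocoupling. 15 to 13 to 12: the bromoalkyne comes from a dibromoalkene and that from an (E)-enal, which fixes the alkene geometry from a cheap source.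

## Other disconnections considered

Alternative 1: The cut is C6–C7. A2, the C7 tertiary alcohol of the bicyclic core with C6 as its silyl ether, would be traced to the ring-contracted α-ketol A1, in which C6 is still bonded to C8 and C8 carries a hydroxyl and an acetyl group.
- Forward step: Al(O-t-Bu)3 would chelate the hydroxyl and acetyl oxygens and induce an α-ketol (acyloin) rearrangement. C6 shifts from C8 to the acetyl carbon, the five-membered carbocycle becomes six-membered, C8 becomes the ketone and the acetyl carbon becomes C7.
- In its favour: the reaction type is established, and here the alternative is better than the chosen plan, whose key step is unprecedented on such a ketone. The syn-periplanar chelate should pass the C8 configuration on to C7 (for the (6R,7R) isomer A1 the model predicts 7S), and C6 migrates with retention. The pyran is already present, so no late gold step is needed.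
- Against it here: C8 offers two migrating groups, C6 and the alkenyl carbon C8a, and an sp2 carbon usually migrates at least as readily, which would give the regioisomeric ring. The Lewis acid and heat act on an acid-labile dienyl ether. A1, a cyclopentene-fused pyran with a quaternary carbinol next to a silyloxy carbon, is no easier to make than 11. A2 still needs the 2,6-disubstituted aroyl group on a tertiary α-keto alcohol, the very acylation that the chosen plan avoids by forming the ester in 3.
- Comparison: structurally both plans move the difficulty into a smaller ring (equal). Mechanistically alternative 1 is safer in its key step and less safe afterwards. In step count, the ester problem and the synthesis of A1 are expected to cost more than the chosen route.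

Alternative 2: The cut runs through the benzoate ring at C1'–C2' and C5'–C6'. A5, the C6 triethylsilyl ether of 19, would come from the C7 but-2-ynoate A3 and the diene A4.
- Forward step: a thermal [4+2] cycloaddition joins the nucleophilic CH2 terminus of A4 to the methyl-bearing alkyne carbon and the ketene-acetal carbon to the carboxyl-bearing one. Loss of methanol and of the silyl group aromatises the adduct.
- In its favour: a slim four-carbon acyl group can be placed on the tertiary C7 oxygen where a 2,6-disubstituted benzoyl group cannot. The polarity of the partners writes the 2-methoxy-4-hydroxy-6-methyl pattern directly, without phenol protection or selective methylation; on this point the alternative is better than the chosen plan, which spends steps 2 and 3 on it.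
- Against it here: it contributes nothing to the core, the two stereocentres or the C7 carbinol centre, all of which are left to other chemistry. But-2-ynoates are sluggish dienophiles, so the heat required meets a substrate with an acid- and heat-sensitive dienyl ether, a β-silyloxy ketone and a second diene that A4 or the ynoate could engage. The most hindered bond is completed in the last steps, where failure costs most.
- Comparison: on the ester question the plans are equal in intent, since neither acylates with the hindered acid. Its key step is a known reaction type, the chosen one is not. Overall step economy is worse unless a short route to A3 exists.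

Alternative 3: The cut is C7–C8. A7, the monocyclic tertiary ketol with the enyne and the silyloxymethyl group in place, would come from the acyclic enal–methyl ketone A6.
- Forward step: a chiral triazolium-derived carbene adds to the aldehyde, the resulting acyl-anion equivalent attacks the methyl ketone, and an intramolecular crossed benzoin reaction closes the carbocycle and creates C7.
- In its favour: the absolute configuration at C7 comes from a catalyst, whereas the chosen plan needs a resolution in step 6, so alternative 3 is better here. Aldehyde–ketone benzoin cyclisations to six-membered tertiary ketols are a known reaction type. A7 shares the enyne, the silyloxymethyl group and the fluoride/gold endgame with 17 (equal).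
- Against it here: the aldehyde is an enal, whose carbene adduct reacts readily as a homoenolate, and its β-carbon carries an alkyne that opens further protonation and redox pathways. C6 in A6 is α to the ketone and can epimerise or lose its silyloxy group under the basic conditions of carbene generation. Catalyst and the C6 stereocentre must be matched. A6 needs a tetrasubstituted alkene of defined geometry with the aldehyde cis to the C5 chain. A7 is again a tertiary alcohol to be acylated with the hindered acid.
- Comparison: structurally it reaches the same monocyclic enyne as the chosen plan but without the ester. Mechanistically it trades an unprecedented metal insertion for a known but here poorly suited organocatalytic step. It needs at least one step more after the key step (acylation) and a longer acyclic prelude.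

Key step: step 9

Remarks on the chemistry, made before the steps:
- The locants C1–C8a of 19 are used for the corresponding atoms of all precursors.
- The stereodescriptors were checked atom by atom: (1S,2R) in 11 corresponds to (6R,7S) in 19 with trans oxygens, so no stereochemical correction is needed.
- An orsellinate with both phenols free would be methylated first at the unchelated C4 hydroxyl, giving the wrong ether, and a 2,6-disubstituted methyl benzoate cannot be saponified in the presence of an aryl silyl ether. The arene therefore enters as free orsellinic acid 1, is esterified by carboxylate alkylation, silylated at C4 and only then methylated at C2.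
- The lactate unit enters as racemic benzyl 2-bromopropanoate 2, because its stereocentre is erased in ketene 9.
- The (E)-propenyl alkyne needs its own source, crotonaldehyde 12.
- The propargylic oxygen carries a tert-butyldimethylsilyl group, so that 14 can be bought and all three silyl groups are alike.
- Assumption: 1, 2, 7, 12 and 14 are purchased. Compound 10 is a racemate and its SMILES lists both enantiomers. The absolute configuration of 11 is to be secured by anomalous-dispersion X-ray diffraction or by chiroptical correlation at the stage of 19.

## Route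

Step 1
Reactants: 1 orsellinic acid (2,4-dihydroxy-6-methylbenzoic acid); 2 benzyl 2-bromopropanoate (racemic)
Product: 3 1-(benzyloxy)-1-oxopropan-2-yl 2,4-dihydroxy-6-methylbenzoate (racemic)
Conditions: KHCO3, DMF, rt
Reagents that add atoms: none
Why: Carboxylate O-alkylation (SN2) at a secondary α-bromo ester; hydrogencarbonate ionises only the carboxylic acid, so the phenols stay free and the hindered carboxyl is esterified without any acyl transfer; the new stereocentre is racemic and disappears in step 5.

Step 2
Reactants: 3 1-(benzyloxy)-1-oxopropan-2-yl 2,4-dihydroxy-6-methylbenzoate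
Product: 4 1-(benzyloxy)-1-oxopropan-2-yl 4-[(tert-butyldimethylsilyl)oxy]-2-hydroxy-6-methylbenzoate
Conditions: TBSCl (1.1 equiv), imidazole, CH2Cl2, 0 °C
Reagents that add atoms: tert-butyldimethylsilyl chloride, CC(C)(C)[Si](C)(C)Cl
Why: Silylation of a phenol; the C2 hydroxyl is held in a hydrogen bond to the ester carbonyl, so one equivalent of silyl chloride should go to the free C4 hydroxyl.

Step 3
Reactants: 4 1-(benzyloxy)-1-oxopropan-2-yl 4-[(tert-butyldimethylsilyl)oxy]-2-hydroxy-6-methylbenzoate
Product: 5 1-(benzyloxy)-1-oxopropan-2-yl 4-[(tert-butyldimethylsilyl)oxy]-2-methoxy-6-methylbenzoate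
Conditions: MeOH, PPh3, DIAD, THF, 0 °C → rt
Reagents that add atoms: methanol, CO
Why: Mitsunobu etherification; the neutral redox conditions methylate the hydrogen-bonded phenol without the carbonate bases that could strip the aryl silyl ether or attack the two esters.

Step 4
Reactants: 5 1-(benzyloxy)-1-oxopropan-2-yl 4-[(tert-butyldimethylsilyl)oxy]-2-methoxy-6-methylbenzoate
Product: 6 2-({4-[(tert-butyldimethylsilyl)oxy]-2-methoxy-6-methylbenzoyl}oxy)propanoic acid (racemic)
Conditions: H2 (1 atm), Pd/C (10 %), EtOAc, rt
Reagents that add atoms: none
Why: Hydrogenolysis of a benzyl ester; no alkene is present yet, and the aryl silyl ether, the aryl methyl ether and the alkyl benzoate are inert.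

Step 5
Reactants: 6 2-({4-[(tert-butyldimethylsilyl)oxy]-2-methoxy-6-methylbenzoyl}oxy)propanoic acid; 7 tert-butyldimethyl(vinyloxy)silane
Product: 10 rac-(1S*,2R*)-2-[(tert-butyldimethylsilyl)oxy]-1-methyl-4-oxocyclobutyl 4-[(tert-butyldimethylsilyl)oxy]-2-methoxy-6-methylbenzoate, via acid chloride 8 (not isolated), via aroyloxy(methyl)ketene 9 (not isolated)
Conditions: (COCl)2, DMF (cat.), CH2Cl2, 0 °C → rt, evaporate; then slow addition to 7 (5 equiv), Et3N (1.2 equiv), toluene, 80 °C
Reagents that add atoms: none
Why: Acid chloride formation, amine dehydrochlorination to the ketene and thermal ketene–enol ether [2+2] cycloaddition; the nucleophilic CH2 terminus of 7 bonds to the ketene carbonyl carbon, so the silyloxy group ends on C6; the small, electronegative acyloxy group is expected to lie on the approach side so that methyl ends cis and acyloxy trans to the silyloxy group (dipole minimisation acts the same way), and the diastereomers are separable on silica. Both stereocentres are formed here as a racemate.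

Step 6
Reactants: 10 rac-(1S*,2R*)-2-[(tert-butyldimethylsilyl)oxy]-1-methyl-4-oxocyclobutyl 4-[(tert-butyldimethylsilyl)oxy]-2-methoxy-6-methylbenzoate
Product: 11 (1S,2R)-2-[(tert-butyldimethylsilyl)oxy]-1-methyl-4-oxocyclobutyl 4-[(tert-butyldimethylsilyl)oxy]-2-methoxy-6-methylbenzoate
Conditions: preparative SFC, amylose tris(3,5-dimethylphenylcarbamate) phase, CO2/i-PrOH
Reagents that add atoms: none
Why: Resolution of a racemate by chromatography on a chiral stationary phase; no bond is changed, and a quaternary C7 and a C6 that is not α to the carbonyl make the ketone configurationally stable.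

Step 7
Reactants: 12 (E)-but-2-enal (crotonaldehyde)
Product: 13 (3E)-1,1-dibromopenta-1,3-diene
Conditions: CBr4, PPh3, CH2Cl2, 0 °C
Reagents that add atoms: carbon tetrabromide, BrC(Br)(Br)Br
Why: Corey–Fuchs (Ramirez) dibromo-olefination through the dibromomethylene ylide; the (E)-alkene of 12 is not touched.

Step 8
Reactants: 13 (3E)-1,1-dibromopenta-1,3-diene; 14 tert-butyldimethyl(prop-2-yn-1-yloxy)silane
Product: 16 tert-butyldimethyl{[(6E)-octa-6-ene-2,4-diyn-1-yl]oxy}silane, via (3E)-1-bromopent-3-en-1-yne 15 (not isolated)
Conditions: NaN(SiMe3)2, THF, −78 → −40 °C, NH4Cl quench; crude solution then added to 14, CuCl (10 mol %), NH2OH·HCl, n-BuNH2, H2O, 0 °C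
Reagents that add atoms: none
Why: Base-induced anti elimination of HBr gives the volatile bromoalkyne, which is used in solution; Cadiot–Chodkiewicz coupling of the copper acetylide of 14 with it forms the unsymmetrical diyne and leaves the (E)-alkene and the silyl ether alone.

Step 9
Reactants: 11 (1S,2R)-2-[(tert-butyldimethylsilyl)oxy]-1-methyl-4-oxocyclobutyl 4-[(tert-butyldimethylsilyl)oxy]-2-methoxy-6-methylbenzoate; 16 tert-butyldimethyl{[(6E)-octa-6-ene-2,4-diyn-1-yl]oxy}silane
Product: 17 (1S,6R)-6-[(tert-butyldimethylsilyl)oxy]-3-{[(tert-butyldimethylsilyl)oxy]methyl}-1-methyl-2-oxo-4-[(3E)-pent-3-en-1-yn-1-yl]cyclohex-3-en-1-yl 4-[(tert-butyldimethylsilyl)oxy]-2-methoxy-6-methylbenzoate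
Conditions: Ni(cod)2 (10 mol %), P(C6H11)3 (20 mol %), toluene, 60 → 90 °C, slow addition of 16 (1.5 equiv)
Reagents that add atoms: none
Why: Proposed new method: zerovalent nickel, formed from Ni(cod)2 and P(C6H11)3, should bind the ketone of 11 and the silyloxymethyl-substituted alkyne of 16 and undergo oxidative cyclisation to an oxanickelacyclopentene in which C8–C8a is formed and nickel sits on C4a, the carbon that carries the second alkyne and can hold the metal as an η3-propargyl unit. β-Carbon elimination from this strained spiro alkoxide then cleaves C8–C5 to a seven-membered nickelacycle, and C(sp3)–C(sp2) reductive elimination forms C4a–C5 and returns zerovalent nickel. The closest known reaction type is the nickel-catalysed intermolecular [4+2] insertion of alkynes into 3-substituted cyclobutanones, which has not been shown for an α-quaternary, α-acyloxy, β-silyloxy cyclobutanone or for an enediyne partner. The carbocycle is closed by that reductive elimination, a formal [4+2] ring expansion from four to six members driven by release of about 25 kcal/mol of ring strain. No stereocentre is created; C7 is quaternary and C6 is never α to a carbonyl or bonded to the metal, so the configuration of 11 should pass unchanged into 17. Three selectivities are needed: cleavage of C8–C5 and not C8–C7, secured by the preference of nickel for the primary CH2 over the quaternary acyloxy-bearing carbon; reaction at the alkyne nearer the silyl ether with C8 bonding to C8a, secured by the directing effect of the conjugated second alkyne and the lower steric demand at C8a; and reductive elimination faster than β-silyloxy elimination from the C5–Ni bond, favoured by the poor leaving-group ability of a bulky silyloxy group and by a metallacycle that keeps Ni–C5–C6–O away from syn-coplanarity.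

Step 10
Reactants: 17 (1S,6R)-6-[(tert-butyldimethylsilyl)oxy]-3-{[(tert-butyldimethylsilyl)oxy]methyl}-1-methyl-2-oxo-4-[(3E)-pent-3-en-1-yn-1-yl]cyclohex-3-en-1-yl 4-[(tert-butyldimethylsilyl)oxy]-2-methoxy-6-methylbenzoate
Product: 18 (1S,6R)-6-hydroxy-3-(hydroxymethyl)-1-methyl-2-oxo-4-[(3E)-pent-3-en-1-yn-1-yl]cyclohex-3-en-1-yl 4-hydroxy-2-methoxy-6-methylbenzoate
Conditions: HF·pyridine (excess), pyridine, THF, 0 °C → rt
Reagents that add atoms: none
Why: Fluoride-mediated cleavage of silyl ethers, driven by Si–F bond formation; the weakly acidic HF·pyridine/pyridine buffer avoids the alkoxide and dienolate chemistry (loss of the C6 oxygen through C5, retro-aldol cleavage, acyl shift) that basic fluoride could start, and the hindered aroyl group should not migrate.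

Step 11
Reactants: 18 (1S,6R)-6-hydroxy-3-(hydroxymethyl)-1-methyl-2-oxo-4-[(3E)-pent-3-en-1-yn-1-yl]cyclohex-3-en-1-yl 4-hydroxy-2-methoxy-6-methylbenzoate
Product: 19 (6R,7S)-6-hydroxy-7-methyl-8-oxo-3-[(1E)-prop-1-en-1-yl]-5,6,7,8-tetrahydro-1H-isochromen-7-yl 4-hydroxy-2-methoxy-6-methylbenzoate
Conditions: AuCl3 (5 mol %), CH2Cl2, 0 °C → rt
Reagents that add atoms: none
Why: Gold-catalysed cycloisomerisation (intramolecular hydroalkoxylation) of a (Z)-2-en-4-yn-1-ol; AuCl3 (trivalent gold) activates the alkyne, the primary hydroxyl attacks C3, which is both the δ-carbon of the ynenone and the carbon best stabilised by the propenyl group, so 6-endo-dig closure is expected over 5-exo, and protodeauration gives the enol ether. No stereocentre is formed or touched.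

## Compound list

1 | orsellinic acid (2,4-dihydroxy-6-methylbenzoic acid) | Cc1cc(O)cc(O)c1C(=O)O | starting material
2 | benzyl 2-bromopropanoate (racemic) | CC(Br)C(=O)OCc1ccccc1 | starting material
3 | 1-(benzyloxy)-1-oxopropan-2-yl 2,4-dihydroxy-6-methylbenzoate (racemic) | CC(OC(=O)c1c(C)cc(O)cc1O)C(=O)OCc1ccccc1 | intermediate
4 | 1-(benzyloxy)-1-oxopropan-2-yl 4-[(tert-butyldimethylsilyl)oxy]-2-hydroxy-6-methylbenzoate (racemic) | CC(OC(=O)c1c(C)cc(O[Si](C)(C)C(C)(C)C)cc1O)C(=O)OCc1ccccc1 | intermediate
5 | 1-(benzyloxy)-1-oxopropan-2-yl 4-[(tert-butyldimethylsilyl)oxy]-2-methoxy-6-methylbenzoate (racemic) | CC(OC(=O)c1c(C)cc(O[Si](C)(C)C(C)(C)C)cc1OC)C(=O)OCc1ccccc1 | intermediate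
6 | 2-({4-[(tert-butyldimethylsilyl)oxy]-2-methoxy-6-methylbenzoyl}oxy)propanoic acid (racemic) | CC(OC(=O)c1c(C)cc(O[Si](C)(C)C(C)(C)C)cc1OC)C(=O)O | intermediate
7 | tert-butyldimethyl(vinyloxy)silane | C=CO[Si](C)(C)C(C)(C)C | starting material
8 | 1-chloro-1-oxopropan-2-yl 4-[(tert-butyldimethylsilyl)oxy]-2-methoxy-6-methylbenzoate (racemic acid chloride) | CC(OC(=O)c1c(C)cc(O[Si](C)(C)C(C)(C)C)cc1OC)C(=O)Cl | intermediate (not isolated)
9 | 1-oxoprop-1-en-2-yl 4-[(tert-butyldimethylsilyl)oxy]-2-methoxy-6-methylbenzoate (aroyloxy(methyl)ketene) | CC(OC(=O)c1c(C)cc(O[Si](C)(C)C(C)(C)C)cc1OC)=C=O | intermediate (not isolated)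
10 | rac-(1S*,2R*)-2-[(tert-butyldimethylsilyl)oxy]-1-methyl-4-oxocyclobutyl 4-[(tert-butyldimethylsilyl)oxy]-2-methoxy-6-methylbenzoate (racemate, both enantiomers written) | O=C1[C@@](C)(OC(=O)c2c(C)cc(O[Si](C)(C)C(C)(C)C)cc2OC)[C@H](O[Si](C)(C)C(C)(C)C)C1.O=C1[C@](C)(OC(=O)c2c(C)cc(O[Si](C)(C)C(C)(C)C)cc2OC)[C@@H](O[Si](C)(C)C(C)(C)C)C1 | intermediate
11 | (1S,2R)-2-[(tert-butyldimethylsilyl)oxy]-1-methyl-4-oxocyclobutyl 4-[(tert-butyldimethylsilyl)oxy]-2-methoxy-6-methylbenzoate | O=C1[C@@](C)(OC(=O)c2c(C)cc(O[Si](C)(C)C(C)(C)C)cc2OC)[C@H](O[Si](C)(C)C(C)(C)C)C1 | intermediate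
12 | (E)-but-2-enal (crotonaldehyde) | C/C=C/C=O | starting material
13 | (3E)-1,1-dibromopenta-1,3-diene | C/C=C/C=C(Br)Br | intermediate
14 | tert-butyldimethyl(prop-2-yn-1-yloxy)silane | C#CCO[Si](C)(C)C(C)(C)C | starting material
15 | (3E)-1-bromopent-3-en-1-yne | C/C=C/C#CBr | intermediate (not isolated)
16 | tert-butyldimethyl{[(6E)-octa-6-ene-2,4-diyn-1-yl]oxy}silane | C/C=C/C#CC#CCO[Si](C)(C)C(C)(C)C | intermediate
17 | (1S,6R)-6-[(tert-butyldimethylsilyl)oxy]-3-{[(tert-butyldimethylsilyl)oxy]methyl}-1-methyl-2-oxo-4-[(3E)-pent-3-en-1-yn-1-yl]cyclohex-3-en-1-yl 4-[(tert-butyldimethylsilyl)oxy]-2-methoxy-6-methylbenzoate | C/C=C/C#CC1=C(CO[Si](C)(C)C(C)(C)C)C(=O)[C@@](C)(OC(=O)c2c(C)cc(O[Si](C)(C)C(C)(C)C)cc2OC)[C@H](O[Si](C)(C)C(C)(C)C)C1 | intermediate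
18 | (1S,6R)-6-hydroxy-3-(hydroxymethyl)-1-methyl-2-oxo-4-[(3E)-pent-3-en-1-yn-1-yl]cyclohex-3-en-1-yl 4-hydroxy-2-methoxy-6-methylbenzoate | C/C=C/C#CC1=C(CO)C(=O)[C@@](C)(OC(=O)c2c(C)cc(O)cc2OC)[C@H](O)C1 | intermediate
19 | (6R,7S)-6-hydroxy-7-methyl-8-oxo-3-[(1E)-prop-1-en-1-yl]-5,6,7,8-tetrahydro-1H-isochromen-7-yl 4-hydroxy-2-methoxy-6-methylbenzoate | C/C=C/C1=CC2=C(CO1)C(=O)[C@@](C)(OC(=O)c1c(C)cc(O)cc1OC)[C@H](O)C2 | target

## Step count and least certain steps

Total step count: 11. Longest linear sequence: 9 steps (steps 1–6, then 9, 10 and 11); steps 7 and 8 form the second branch.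

Step 9 (carries the proposed new method). What may go wrong: consumption of the diyne by nickel-mediated oligomerisation while the hindered ketone of 11 fails to enter oxidative cyclisation. The α-quaternary centre slows carbonyl binding, the α-acyloxy C–O bond can itself add oxidatively to zerovalent nickel, and once the metallacycle exists, opening toward C7, loss of the C6 silyloxy group by β-elimination or reaction at the wrong alkyne can compete. Fallback, made of known reactions only, sets out from 11 (with 13) and comes back at 17:
- Two successive diazomethane ring homologations (Büchner–Curtius–Schlotterbeck reaction; as with other α-heteroatom-substituted cyclobutanones, the CH2 carbon and not the acyloxy-bearing carbon should migrate) would give first the cyclopentanone F1 (CH2N2, Et2O, 0 °C) and then the cyclohexanone F2 (CH2N2, BF3·OEt2), with both stereocentres and the ester carried along.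
- F2 can enolise only toward C8a, so dehydrogenation with IBX should give the enone F3.
- Conjugate transfer of the alkynyl group from the alkynylalane F4 (made in the flask from 13 with n-BuLi and then Me2AlCl) under Ni(acac)2/i-Bu2AlH catalysis, with interception of the enolate so formed by monomeric formaldehyde, would give the hydroxymethyl ketone F5.
- Silylation (TBSCl, imidazole) to the silyl ether F6 and a second dehydrogenation toward C4a (IBX, or selenoxide elimination) would deliver 17.

Step 5. What may go wrong: slow cycloaddition that lets the ketene oligomerise, incomplete trans selectivity because methyl and acyloxy differ little in effective size, and base-induced loss of the silyloxy group from the product. A racemate also means that half of the material is discarded in step 6. Fallback, from 8 (made from 6 as in step 5) back to 11: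
- The cycloaddition is run with the enantiopure auxiliary enol ether F7 in place of 7 (drawn as the (R)-auxiliary; the enantiomer that leads to the (1S,2R) ring would be used). The bulky 1-arylethyl group shields one face of the enol ether, and the cycloadducts are diastereomers separable on silica; this gives the auxiliary cycloadduct F8.
- Acidolysis of the benzylic ether (CF3CO2H, CH2Cl2, 0 °C) would give the hydroxy ketone F9, and silylation (TBSOTf, 2,6-lutidine) returns 11 without a resolution.

Step 10. What may go wrong: incomplete cleavage of the hindered C6 silyl ether and of the aryl silyl ether under conditions mild enough for the ynenone. If more basic fluoride is used to force it, elimination through the C5 dienolate or retro-aldol cleavage can follow. Fallback with a staged order, from 17 back to 19: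
- Brief exposure to HF·pyridine at 0 °C (or PPTS in MeOH) removes only the primary silyl ether and gives the primary alcohol F10.
- AuCl3 then closes the pyran to the bis-silyl ether F11, whose vinylogous-ester character makes C5 less acidic.
- Bu4NF buffered with AcOH removes the two remaining silyl groups to give 19.

Step 11. What may go wrong: attack of the hydroxyl at C4 (5-exo) followed by isomerisation to a fused furan, the usual fate of simple (Z)-enynols, or acid-promoted hydration of the product enol ether by traces of HCl from the gold salt. Fallback by an amine relay, from 18 back to 19: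
- Pyrrolidine (THF, 0 °C) adds in conjugate 1,6-fashion to C3, which fixes the regiochemistry and gives the dienaminone F12.
- Mild acid (AcOH or silica gel) then lets the C1 hydroxyl add to the iminium-like C3 and expel pyrrolidine, which forms the same enol ether without a metal.

Step 8. What may go wrong: loss or decomposition of the volatile bromoalkyne before coupling, and homocoupling of either alkyne. Fallback with reversed polarity, from 13 and 14 back to 16:
- 14 is converted into the bench-stable bromoalkyne F13 (NBS, AgNO3 cat., acetone).
- 13 is converted in one flask into the alkynylzinc chloride F14 (n-BuLi, 2 equiv, then ZnCl2).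
- Negishi-type coupling with Pd(PPh3)4 (zerovalent palladium) joins the two to give 16.

## Further compounds

F1 | step 9 | (1S,2R)-2-[(tert-butyldimethylsilyl)oxy]-1-methyl-5-oxocyclopentyl 4-[(tert-butyldimethylsilyl)oxy]-2-methoxy-6-methylbenzoate | O=C1[C@@](C)(OC(=O)c2c(C)cc(O[Si](C)(C)C(C)(C)C)cc2OC)[C@H](O[Si](C)(C)C(C)(C)C)CC1
F2 | step 9 | (1S,2R)-2-[(tert-butyldimethylsilyl)oxy]-1-methyl-6-oxocyclohexyl 4-[(tert-butyldimethylsilyl)oxy]-2-methoxy-6-methylbenzoate | O=C1[C@@](C)(OC(=O)c2c(C)cc(O[Si](C)(C)C(C)(C)C)cc2OC)[C@H](O[Si](C)(C)C(C)(C)C)CCC1
F3 | step 9 | (1S,6R)-6-[(tert-butyldimethylsilyl)oxy]-1-methyl-2-oxocyclohex-3-en-1-yl 4-[(tert-butyldimethylsilyl)oxy]-2-methoxy-6-methylbenzoate | O=C1[C@@](C)(OC(=O)c2c(C)cc(O[Si](C)(C)C(C)(C)C)cc2OC)[C@H](O[Si](C)(C)C(C)(C)C)CC=C1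
F4 | step 9 | dimethyl[(3E)-pent-3-en-1-yn-1-yl]aluminium | C/C=C/C#C[Al](C)C
F5 | step 9 | (1S,6R)-6-[(tert-butyldimethylsilyl)oxy]-3-(hydroxymethyl)-1-methyl-2-oxo-4-[(3E)-pent-3-en-1-yn-1-yl]cyclohexyl 4-[(tert-butyldimethylsilyl)oxy]-2-methoxy-6-methylbenzoate (mixture at C3 and C4 of the ring) | O=C1[C@@](C)(OC(=O)c2c(C)cc(O[Si](C)(C)C(C)(C)C)cc2OC)[C@H](O[Si](C)(C)C(C)(C)C)CC(C#C/C=C/C)C1CO
F6 | step 9 | (1S,6R)-6-[(tert-butyldimethylsilyl)oxy]-3-{[(tert-butyldimethylsilyl)oxy]methyl}-1-methyl-2-oxo-4-[(3E)-pent-3-en-1-yn-1-yl]cyclohexyl 4-[(tert-butyldimethylsilyl)oxy]-2-methoxy-6-methylbenzoate (mixture at C3 and C4 of the ring) | O=C1[C@@](C)(OC(=O)c2c(C)cc(O[Si](C)(C)C(C)(C)C)cc2OC)[C@H](O[Si](C)(C)C(C)(C)C)CC(C#C/C=C/C)C1CO[Si](C)(C)C(C)(C)C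
F7 | step 5 | 2-[(1R)-1-(ethenyloxy)ethyl]-1,3,5-tri(propan-2-yl)benzene | C=CO[C@H](C)c1c(C(C)C)cc(C(C)C)cc1C(C)C
F8 | step 5 | (1S,2R)-1-methyl-4-oxo-2-{(1R)-1-[2,4,6-tri(propan-2-yl)phenyl]ethoxy}cyclobutyl 4-[(tert-butyldimethylsilyl)oxy]-2-methoxy-6-methylbenzoate | O=C1[C@@](C)(OC(=O)c2c(C)cc(O[Si](C)(C)C(C)(C)C)cc2OC)[C@H](O[C@H](C)c2c(C(C)C)cc(C(C)C)cc2C(C)C)C1
F9 | step 5 | (1S,2R)-2-hydroxy-1-methyl-4-oxocyclobutyl 4-[(tert-butyldimethylsilyl)oxy]-2-methoxy-6-methylbenzoate | O=C1[C@@](C)(OC(=O)c2c(C)cc(O[Si](C)(C)C(C)(C)C)cc2OC)[C@H](O)C1
F10 | step 10 | (1S,6R)-6-[(tert-butyldimethylsilyl)oxy]-3-(hydroxymethyl)-1-methyl-2-oxo-4-[(3E)-pent-3-en-1-yn-1-yl]cyclohex-3-en-1-yl 4-[(tert-butyldimethylsilyl)oxy]-2-methoxy-6-methylbenzoate | C/C=C/C#CC1=C(CO)C(=O)[C@@](C)(OC(=O)c2c(C)cc(O[Si](C)(C)C(C)(C)C)cc2OC)[C@H](O[Si](C)(C)C(C)(C)C)C1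
F11 | step 10 | (6R,7S)-6-[(tert-butyldimethylsilyl)oxy]-7-methyl-8-oxo-3-[(1E)-prop-1-en-1-yl]-5,6,7,8-tetrahydro-1H-isochromen-7-yl 4-[(tert-butyldimethylsilyl)oxy]-2-methoxy-6-methylbenzoate | C/C=C/C1=CC2=C(CO1)C(=O)[C@@](C)(OC(=O)c1c(C)cc(O[Si](C)(C)C(C)(C)C)cc1OC)[C@H](O[Si](C)(C)C(C)(C)C)C2
F12 | step 11 | (1S,6R)-6-hydroxy-3-(hydroxymethyl)-1-methyl-2-oxo-4-[(3E)-2-(pyrrolidin-1-yl)penta-1,3-dien-1-yl]cyclohex-3-en-1-yl 4-hydroxy-2-methoxy-6-methylbenzoate (enamine geometry not defined) | C/C=C/C(N1CCCC1)=CC1=C(CO)C(=O)[C@@](C)(OC(=O)c2c(C)cc(O)cc2OC)[C@H](O)C1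
F13 | step 8 | [(3-bromoprop-2-yn-1-yl)oxy](tert-butyl)dimethylsilane | BrC#CCO[Si](C)(C)C(C)(C)C
F14 | step 8 | chloro[(3E)-pent-3-en-1-yn-1-yl]zinc | C/C=C/C#C[Zn]Cl
A1 | alternative 1 | 1-{(6R,7R)-6-[(tert-butyldimethylsilyl)oxy]-7-hydroxy-3-[(1E)-prop-1-en-1-yl]-1,5,6,7-tetrahydrocyclopenta[c]pyran-7-yl}ethan-1-one | C/C=C/C1=CC2=C(CO1)[C@](O)(C(C)=O)[C@H](O[Si](C)(C)C(C)(C)C)C2
A2 | alternative 1 | (6R,7S)-6-[(tert-butyldimethylsilyl)oxy]-7-hydroxy-7-methyl-3-[(1E)-prop-1-en-1-yl]-1,5,6,7-tetrahydro-8H-isochromen-8-one | C/C=C/C1=CC2=C(CO1)C(=O)[C@@](C)(O)[C@H](O[Si](C)(C)C(C)(C)C)C2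
A3 | alternative 2 | (6R,7S)-7-methyl-8-oxo-3-[(1E)-prop-1-en-1-yl]-6-[(triethylsilyl)oxy]-5,6,7,8-tetrahydro-1H-isochromen-7-yl but-2-ynoate | C/C=C/C1=CC2=C(CO1)C(=O)[C@@](C)(OC(=O)C#CC)[C@H](O[Si](CC)(CC)CC)C2
A4 | alternative 2 | 1,1-dimethoxy-3-[(trimethylsilyl)oxy]buta-1,3-diene | C=C(O[Si](C)(C)C)C=C(OC)OC
A5 | alternative 2 | (6R,7S)-7-methyl-8-oxo-3-[(1E)-prop-1-en-1-yl]-6-[(triethylsilyl)oxy]-5,6,7,8-tetrahydro-1H-isochromen-7-yl 4-hydroxy-2-methoxy-6-methylbenzoate | C/C=C/C1=CC2=C(CO1)C(=O)[C@@](C)(OC(=O)c1c(C)cc(O)cc1OC)[C@H](O[Si](CC)(CC)CC)C2
A6 | alternative 3 | (2E,5R)-5-[(tert-butyldimethylsilyl)oxy]-6-oxo-3-[(3E)-pent-3-en-1-yn-1-yl]-2-{[(triethylsilyl)oxy]methyl}hept-2-enal | O=C/C(CO[Si](CC)(CC)CC)=C(/C#C/C=C/C)C[C@@H](O[Si](C)(C)C(C)(C)C)C(C)=O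
A7 | alternative 3 | (5R,6S)-5-[(tert-butyldimethylsilyl)oxy]-6-hydroxy-6-methyl-3-[(3E)-pent-3-en-1-yn-1-yl]-2-{[(triethylsilyl)oxy]methyl}cyclohex-2-en-1-one | C/C=C/C#CC1=C(CO[Si](CC)(CC)CC)C(=O)[C@@](C)(O)[C@H](O[Si](C)(C)C(C)(C)C)C1
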